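**Remark on numbering and assumptions.** Quinic acid numbering is used for the carbocycle throughout: C1 is the carbinol bearing the carboxyl carbon C7, C3 carries the caffeate, C4 the p-coumarate, C5 the free hydroxyl, and C2 and C6 are methylenes. The target 23 is then 3-O-caffeoyl-4-O-p-coumaroylquinic acid, (1R,3R,4S,5R). Oxolane numbering appears only inside the names of the lactone intermediates. TBS = tert-butyldimethylsilyl, TBDPS = tert-butyldiphenylsilyl. The acid chlorides 16 and 20 are assumed to be used crude after evaporation.

## The problem

The target 23 is a monocyclic cyclohexane: C1 carries a hydroxyl and the carboxyl carbon C7, C3 and C4 carry two different hydroxycinnamates, C5 carries a free hydroxyl, and O1, O3 and O4 lie on one face while O5 and C7 lie on the other. With no ring fusion to lean on, the four stereocentres have to be related through a temporary ring. C5 is the natural anchor, because C7 is cis to O5 and the two can be tied as a γ-lactone (C7, C1, C6, C5, O5). This lactone fixes C1 relative to C5 across a five-membered ring and turns C2–C3–C4 into a bridge whose two faces are different, so C5 can control C1 directly and C3 and C4 through the bicycle. The second problem is regiochemical: of three secondary hydroxyls one must stay free and two must carry different acyl groups, the tertiary O1 must stay free, and acyl groups move easily between neighbouring quinate hydroxyls under base. The fragile groups are the two cinnamate esters (base, nucleophiles, hydrogenation, migration), the catechol (oxidation) and, on the way, an α-acyloxy aldehyde and a β-silyloxy aldehyde that epimerise or eliminate with base. The esters therefore go on late and everything after them is acidic or neutral. The feature that makes the key step possible is that, once C7 and O5 are held in the lactone, the remaining ring bond C3–C4 joins two carbinol carbons with cis oxygens. It is thus a pinacol bond between an acetaldehyde arm on C1 (C2–C3) and a formyl group on C5 (C4), and these two arms are cis on the lactone ring. The same lactone keeps O5 and C7 masked while O3 and O4 are acylated.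

## Retrosynthesis

**23 back to 21.** No skeletal bond is cut. The C7–O5 bond is re-formed as the lactone, the three phenols are masked as acetates and O1 as a TBS ether, which leads through 22 to 21. Acetates are chosen because aqueous acid removes them and opens the lactone in the same operation without touching cinnamates. Base or hydrogenolysis would not be tolerated. The forward steps must cleave a hindered tertiary silyl ether (fluoride under acidic conditions) and then hydrolyse without acyl migration.

**21 back to 13.** The two ester C–O bonds are cut, first O4–acyl (21 to 17 plus acid 19, used as its chloride 20), then O3–acyl (17 to 13 plus acid 15, used as its chloride 16). The acids come from p-coumaric acid 18 and caffeic acid 14 by acetylation. Acylating O3 first is preferred over the reverse order because O3 is equatorial in the bicycle and O4 is axial, so the more reactive hydroxyl takes the first acyl group. O5 and C7 cannot interfere because they are the lactone, and O1 cannot because it is silylated. The precursor 13 is a bicyclic diol with no aromatic parts. The forward reactions must discriminate between two secondary hydroxyls and must not let the first ester migrate.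

**13 back to 12 (the strategic cut).** The C3–C4 bond is cut to give the dialdehyde 12. The other ring bonds are poorer choices: C1–C2 or C5–C6 would call for aldol or alkylation chemistry next to a quaternary carbinol and would set only one centre. Closing the same C3–C4 bond as an alkene and dihydroxylating it costs two steps (this is kept as the reserve). The pinacol cut removes the carbocycle and two stereocentres at once and leaves a monocyclic lactone with two stereocentres. The forward reaction must give the cis diol on the face away from the lactone bridge and must reduce aldehydes in the presence of a lactone. O1 is carried as a silyl ether so that 12 has no β-hydroxy aldehyde and 13 can be extracted and acylated cleanly.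

**12 back to 8.** The two carbonyls are traced to stable precursors. The C3 aldehyde comes from the terminal alkene of an allyl group (one carbon lost on ozonolysis, 12 from 10). The C4 aldehyde comes from a primary alcohol (10 from 9), itself freed from the TBDPS ether 8. The fragile dialdehyde is thus made in the last operation before it is used. The forward steps need a fluoride cleavage that spares the tertiary TBS ether and oxidations that do not epimerise C5.

**8 back to 1 and 3.** At the lactone α-carbon C1 the C1–O1 bond and the C1–C2 bond are cut, giving 7, then 5, then the silyl lactone 2 and allyl bromide 3. Compound 2 is the silyl ether of the commercial (R)-hydroxymethyl lactone 1. The order of the two enolate reactions is the point: the second electrophile enters anti to the C5 side chain, so oxygen must come last to be trans to it and push the allyl group cis. The reverse order would give the wrong C1 epimer. This reduces the problem to one purchased stereocentre.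

## Roads not taken

**Alternative 1:** The cut is through C1–O1 and C4–O4 at once. Singlet oxygen (O2, light, tetraphenylporphyrin sensitiser) would add across C1 and C4 of the dienoate A1, anti to the C5 silyloxy group, to give the endoperoxide A2.
- Merits: two C–O bonds and the cis-1,4 relation of O1 and O4 come from one reagent and one existing stereocentre. O4 is unveiled on O–O cleavage while O3 arrives later, so the two acylation sites would be differentiated by timing. That is better than the chosen plan, which relies on an equatorial/axial rate difference.
- Weak points: A1 is a cyclohexadiene with a leaving group next to the diene and can aromatise by elimination, and it needs its own enantioselective synthesis. The ene reaction and base-induced rearrangement of A2 at C4–H compete. After the peroxide is reduced, O3 still has to be added to C3 and hydrogen to C2 across the remaining alkene. A directed epoxidation is plausible, but hydride opening would have to occur at C2, next to the quaternary C1, which is the more hindered end.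
- Comparison: the chosen plan sets O3 and O4 together with the ring in one step from a stable, purchasable lactone and has no regiochemical hydration problem. Against the alternative's cleaner O3/O4 differentiation it sets a reserve end-game in which O3 is blocked as a silyl ether.

**Alternative 2:** The cut is the C1–O1 bond of a quinate made from methyl shikimate A3. A peracid (trifluoroperacetic acid for this electron-poor alkene) would epoxidise C1=C2 on the O3 face to give A4, and reductive opening at C2 would give methyl quinate A5.
- Merits: C3, C4 and C5 are bought with the correct configuration, the allylic O3–H directs the oxidant to the right face, and the carbocyclic core is reached in two or three steps. In step count to the core this road is clearly shorter than the chosen plan (eight steps to 13).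
- Weak points: the conjugated ester makes the alkene a poor partner for electrophilic oxidants. The usual reductants for α,β-epoxy esters break the Cα–O bond and would delete O1 instead of O2. Delivering hydrogen to C2 would probably need a halide opening followed by radical dehalogenation, with the ester at risk from hydride reagents. A5 then has three free secondary hydroxyls and a free O1, so it must still be lactonised onto O5 and protected at O1 before the two different esters can be placed, which lengthens the end-game.
- Comparison: the chosen plan costs more steps and buys independence from the cyclitol chiral pool, access to either enantiomer from either enantiomer of 1, and an intermediate 13 in which O5, C7 and O1 are already masked when O3 and O4 appear.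

**Alternative 3:** The cut is through C1–C6 and C2–C3. Buta-1,3-diene A6 and 2-(benzoyloxy)acrolein A7 would undergo an enantioselective Diels–Alder reaction under a chiral primary ammonium salt to give A8. Oxidation to the acid, halolactonisation onto C5, elimination to the bicyclic alkene A9 and cis-dihydroxylation would then relay the C1 centre to C5, C3 and C4.
- Merits: achiral feedstocks, a catalytic source of chirality, and every later centre set by the bridging lactone. It reaches an O1-benzoyl analogue of 13 in about five steps, which is shorter than the chosen plan.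
- Weak points: the absolute configuration rests on one catalytic step with a gaseous, unbiased diene, and the single stereocentre of A8 is defined only by the position of a remote alkene, so any shortfall in enantiomeric purity is carried to the end. The O1 benzoate cannot be removed after the cinnamates are in place, since base would cleave or scramble them, and would have to be exchanged first (two more steps).
- Comparison: the chosen plan takes its absolute configuration from an enantiopure building block, closes the ring and sets two centres in one reduction, and carries O1 as a silyl ether that leaves under acidic fluoride. The alkene-plus-dihydroxylation logic of this alternative is kept as the reserve for the key step.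

Key step: step 8

## Route

Step 1
Reactants: 1 (5R)-5-(hydroxymethyl)oxolan-2-one
Product: 2 (5R)-5-{[(tert-butyldiphenylsilyl)oxy]methyl}oxolan-2-one
Conditions: TBDPSCl, imidazole, DMF, 0 °C → rt
Reagents that add atoms: tert-butyl(chloro)diphenylsilane (TBDPSCl), CC(C)(C)[Si](Cl)(c1ccccc1)c1ccccc1
Why: Standard silyl ether formation on a primary alcohol; the bulky silyloxymethyl group is the stereocontrol element for step 3 and the stereocentre is not involved.

Step 2
Reactants: 2 (5R)-5-{[(tert-butyldiphenylsilyl)oxy]methyl}oxolan-2-one; 3 allyl bromide
Product: 5 (3S,5R)-3-allyl-5-{[(tert-butyldiphenylsilyl)oxy]methyl}oxolan-2-one, via lithium enolate 4 (not isolated)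
Conditions: LiN(iPr)2, THF, −78 °C; then allyl bromide, −78 → −40 °C
Reagents that add atoms: none
Why: Lactone enolate alkylation; the allyl group should enter mainly trans to the silyloxymethyl group (1,3-induction), but this centre is made planar again in step 3, so the selectivity here is of no consequence.

Step 3
Reactants: 5 (3S,5R)-3-allyl-5-{[(tert-butyldiphenylsilyl)oxy]methyl}oxolan-2-one
Product: 7 (3S,5R)-3-allyl-3-hydroxy-5-{[(tert-butyldiphenylsilyl)oxy]methyl}oxolan-2-one, via potassium enolate 6 (not isolated)
Conditions: KN(SiMe3)2, THF, −78 °C; then 2-(phenylsulfonyl)-3-phenyloxaziridine, −78 °C; AcOH quench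
Reagents that add atoms: 2-(phenylsulfonyl)-3-phenyloxaziridine, O=S(=O)(c1ccccc1)N1OC1c1ccccc1
Why: Enolate hydroxylation with an N-sulfonyloxaziridine; the oxidant should approach the planar enolate anti to the silyloxymethyl group (1,3-asymmetric induction in γ-butyrolactone enolates), so the new hydroxyl is trans and the allyl group cis to the C5 side chain, which sets C1; the potassium enolate limits addition to the sulfonimine by-product.

Step 4
Reactants: 7 (3S,5R)-3-allyl-3-hydroxy-5-{[(tert-butyldiphenylsilyl)oxy]methyl}oxolan-2-one
Product: 8 (3S,5R)-3-allyl-3-[(tert-butyldimethylsilyl)oxy]-5-{[(tert-butyldiphenylsilyl)oxy]methyl}oxolan-2-one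
Conditions: TBSOTf, 2,6-lutidine, CH2Cl2, 0 °C → rt
Reagents that add atoms: tert-butyldimethylsilyl trifluoromethanesulfonate (TBSOTf), CC(C)(C)[Si](C)(C)OS(=O)(=O)C(F)(F)F
Why: Silyl triflate silylation of a tertiary alcohol; the α-carbon is quaternary, so no ketene acetal can form, and the silyl ether removes the β-hydroxy aldehyde and triol problems from the later steps.

Step 5
Reactants: 8 (3S,5R)-3-allyl-3-[(tert-butyldimethylsilyl)oxy]-5-{[(tert-butyldiphenylsilyl)oxy]methyl}oxolan-2-one
Product: 9 (3S,5R)-3-allyl-3-[(tert-butyldimethylsilyl)oxy]-5-(hydroxymethyl)oxolan-2-one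
Conditions: TBAF, AcOH, THF, 0 °C → rt
Reagents that add atoms: none
Why: Fluoride desilylation; fluoride attacks the unhindered primary silyl ether far faster than the tertiary one on a quaternary carbon, and the acetic acid buffer protects the lactone.

Step 6
Reactants: 9 (3S,5R)-3-allyl-3-[(tert-butyldimethylsilyl)oxy]-5-(hydroxymethyl)oxolan-2-one
Product: 10 (2R,4S)-4-allyl-4-[(tert-butyldimethylsilyl)oxy]-5-oxooxolane-2-carbaldehyde
Conditions: Dess–Martin periodinane, CH2Cl2, 0 °C → rt
Reagents that add atoms: none
Why: Dess–Martin oxidation of a primary alcohol under non-basic conditions, chosen so that the α-acyloxy aldehyde centre (C5) is not epimerised; the alkene is inert.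

Step 7
Reactants: 10 (2R,4S)-4-allyl-4-[(tert-butyldimethylsilyl)oxy]-5-oxooxolane-2-carbaldehyde
Product: 12 2-[(3R,5R)-3-[(tert-butyldimethylsilyl)oxy]-5-formyl-2-oxooxolan-3-yl]acetaldehyde, via ozonide 11 (not isolated)
Conditions: O3, CH2Cl2, −78 °C (indicator end point); then PPh3, −78 °C → rt
Reagents that add atoms: ozone, [O-][O+]=O
Why: Ozonolysis of a terminal alkene (Criegee mechanism) with neutral phosphine reduction of the ozonide; no base is present, so the dialdehyde should survive to be passed through a short silica plug and used at once.

Step 8
Reactants: 12 2-[(3R,5R)-3-[(tert-butyldimethylsilyl)oxy]-5-formyl-2-oxooxolan-3-yl]acetaldehyde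
Product: 13 (1S,3R,4R,5R)-1-[(tert-butyldimethylsilyl)oxy]-3,4-dihydroxy-6-oxabicyclo[3.2.1]octan-7-one (1-O-TBS-quinide)
Conditions: SmI2 (0.1 M in THF), t-BuOH, THF, −78 → −20 °C, slow addition of 12 at high dilution; aqueous NaHCO3 work-up
Reagents that add atoms: none
Why: Samarium diiodide (divalent samarium) transfers one electron to an aldehyde of 12, most readily the α-oxygenated C4 aldehyde, and the samarium-bound ketyl adds to the second aldehyde held on the same trivalent samarium centre; a second equivalent reduces the resulting alkoxy radical and tert-butanol protonates the diolate. The closest known reaction type is the SmI2 pinacol cyclisation of 1,6-dialdehydes to cis-cyclohexane-1,2-diols, as used for cyclitols. The cyclohexane ring closes by 6-exo-trig attack of the ketyl carbon on the other carbonyl carbon (C3–C4), which is possible only because the two arms are cis on the lactone, and this gives the bridged 6-oxabicyclo[3.2.1]octanone directly. The cis relation of O3 and O4 follows from the samarium bridge between the two oxygens in the transition state. Their relation to the rest is set by C5: the C4–O bond avoids the C5–O5 dipole and takes the axial position anti to the lactone bridge, and the other cis diol would put O3 axial underneath that bridge, so both new centres are controlled by the existing ones. The step needs selectivity for the aldehydes over the lactone and the C5–O5 bond; working at −78 °C without HMPA, where esters are not reduced, and the speed of the intramolecular coupling should secure it. High dilution and slow addition suppress intermolecular pinacols. The tertiary silyl ether keeps O1 off the metal and makes 13 extractable.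

Step 9
Reactants: 14 caffeic acid
Product: 15 (E)-3-(3,4-diacetoxyphenyl)prop-2-enoic acid
Conditions: Ac2O, pyridine, rt; then H2O, dilute HCl work-up
Reagents that add atoms: acetic anhydride, CC(=O)OC(C)=O
Why: Acetylation of both phenols; any mixed anhydride at the carboxyl group is hydrolysed on aqueous work-up, and the alkene geometry is untouched.

Step 10
Reactants: 13 1-O-TBS-quinide; 15 (E)-3-(3,4-diacetoxyphenyl)prop-2-enoic acid
Product: 17 1-O-TBS-3-O-[(E)-3,4-diacetoxycinnamoyl]-1,5-quinide (13 acylated on the equatorial O3 with O4 free), via 3,4-diacetoxycinnamoyl chloride 16 (not isolated)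
Conditions: 15, (COCl)2, cat. DMF, CH2Cl2, 0 °C → rt, evaporate; then 13, pyridine, CH2Cl2, −40 → 0 °C
Reagents that add atoms: none
Why: Acid chloride formation followed by acylation in pyridine; the equatorial O3 is more accessible than the axial O4 next to the bridgehead, so one equivalent at low temperature without DMAP should acylate O3; O1 is silylated and O5 is the lactone oxygen.

Step 11
Reactants: 18 p-coumaric acid
Product: 19 (E)-3-(4-acetoxyphenyl)prop-2-enoic acid
Conditions: Ac2O, pyridine, rt; then H2O, dilute HCl work-up
Reagents that add atoms: acetic anhydride, CC(=O)OC(C)=O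
Why: Phenol acetylation as in step 9.

Step 12
Reactants: 17 1-O-TBS-3-O-[(E)-3,4-diacetoxycinnamoyl]-1,5-quinide; 19 (E)-3-(4-acetoxyphenyl)prop-2-enoic acid
Product: 21 1-O-TBS-3-O-[(E)-3,4-diacetoxycinnamoyl]-4-O-[(E)-4-acetoxycinnamoyl]-1,5-quinide, via 4-acetoxycinnamoyl chloride 20 (not isolated)
Conditions: 19, (COCl)2, cat. DMF, CH2Cl2, 0 °C → rt, evaporate; then 17, pyridine, cat. DMAP, CH2Cl2, 0 °C → rt
Reagents that add atoms: none
Why: DMAP-catalysed acylation of the only free hydroxyl (axial O4) with an excess of acid chloride; adding the chloride before the catalyst keeps the alcohol from standing with base, which limits migration of the O3 ester.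

Step 13
Reactants: 21 1-O-TBS-3-O-[(E)-3,4-diacetoxycinnamoyl]-4-O-[(E)-4-acetoxycinnamoyl]-1,5-quinide
Product: 22 3-O-[(E)-3,4-diacetoxycinnamoyl]-4-O-[(E)-4-acetoxycinnamoyl]-1,5-quinide (free tertiary O1–H)
Conditions: HF·pyridine, THF, 0 °C → rt (polypropylene vessel)
Reagents that add atoms: none
Why: Acidic fluoride cleavage of a hindered tertiary silyl ether; aryl acetates, cinnamates and the lactone are stable, and no basic species is present that could move an acyl group.

Step 14
Reactants: 22 3-O-[(E)-3,4-diacetoxycinnamoyl]-4-O-[(E)-4-acetoxycinnamoyl]-1,5-quinide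
Product: 23 (1R,3R,4S,5R)-3-{[(E)-3-(3,4-dihydroxyphenyl)prop-2-enoyl]oxy}-1,5-dihydroxy-4-{[(E)-3-(4-hydroxyphenyl)prop-2-enoyl]oxy}cyclohexane-1-carboxylic acid
Conditions: 2 M aq. HCl, THF, rt; reverse-phase chromatography
Reagents that add atoms: water, O
Why: Acid-catalysed hydrolysis; aryl acetates and the strained bridged lactone should hydrolyse much faster than the conjugated cinnamates, and acid (unlike base) does not promote acyl migration to the liberated O5; no stereocentre is touched.

## Compound list

1 | (5R)-5-(hydroxymethyl)oxolan-2-one | OC[C@H]1CCC(=O)O1 | starting material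
2 | (5R)-5-{[(tert-butyldiphenylsilyl)oxy]methyl}oxolan-2-one | CC(C)(C)[Si](OC[C@H]1CCC(=O)O1)(c1ccccc1)c1ccccc1 | intermediate
3 | allyl bromide (3-bromoprop-1-ene) | C=CCBr | starting material
4 | lithium enolate of 2 | [Li+].[O-]C1=CC[C@H](CO[Si](c2ccccc2)(c2ccccc2)C(C)(C)C)O1 | intermediate (not isolated)
5 | (3S,5R)-3-allyl-5-{[(tert-butyldiphenylsilyl)oxy]methyl}oxolan-2-one (allyl trans to the side chain) | C=CC[C@H]1C[C@H](CO[Si](c2ccccc2)(c2ccccc2)C(C)(C)C)OC1=O | intermediate
6 | potassium enolate of 5 | [K+].[O-]C1=C(CC=C)C[C@H](CO[Si](c2ccccc2)(c2ccccc2)C(C)(C)C)O1 | intermediate (not isolated)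
7 | (3S,5R)-3-allyl-3-hydroxy-5-{[(tert-butyldiphenylsilyl)oxy]methyl}oxolan-2-one (OH trans, allyl cis to the side chain) | C=CC[C@]1(O)C[C@H](CO[Si](c2ccccc2)(c2ccccc2)C(C)(C)C)OC1=O | intermediate
8 | (3S,5R)-3-allyl-3-[(tert-butyldimethylsilyl)oxy]-5-{[(tert-butyldiphenylsilyl)oxy]methyl}oxolan-2-one | C=CC[C@]1(O[Si](C)(C)C(C)(C)C)C[C@H](CO[Si](c2ccccc2)(c2ccccc2)C(C)(C)C)OC1=O | intermediate
9 | (3S,5R)-3-allyl-3-[(tert-butyldimethylsilyl)oxy]-5-(hydroxymethyl)oxolan-2-one | C=CC[C@]1(O[Si](C)(C)C(C)(C)C)C[C@H](CO)OC1=O | intermediate
10 | (2R,4S)-4-allyl-4-[(tert-butyldimethylsilyl)oxy]-5-oxooxolane-2-carbaldehyde | C=CC[C@]1(O[Si](C)(C)C(C)(C)C)C[C@H](C=O)OC1=O | intermediate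
11 | ozonide of 10 (1,2,4-trioxolane at the former allyl terminus, ring centres as in 10, trioxolane carbon unassigned) | C1(C[C@]2(O[Si](C)(C)C(C)(C)C)C[C@H](C=O)OC2=O)OCOO1 | intermediate (not isolated)
12 | 2-[(3R,5R)-3-[(tert-butyldimethylsilyl)oxy]-5-formyl-2-oxooxolan-3-yl]acetaldehyde | O=CC[C@]1(O[Si](C)(C)C(C)(C)C)C[C@H](C=O)OC1=O | intermediate
13 | (1S,3R,4R,5R)-1-[(tert-butyldimethylsilyl)oxy]-3,4-dihydroxy-6-oxabicyclo[3.2.1]octan-7-one (1-O-TBS-quinide) | O[C@H]1[C@H]2C[C@@](O[Si](C)(C)C(C)(C)C)(C[C@H]1O)C(=O)O2 | intermediate
14 | caffeic acid | OC(=O)/C=C/c1ccc(O)c(O)c1 | starting material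
15 | (E)-3-(3,4-diacetoxyphenyl)prop-2-enoic acid | CC(=O)Oc1ccc(/C=C/C(=O)O)cc1OC(C)=O | intermediate
16 | (E)-3-(3,4-diacetoxyphenyl)prop-2-enoyl chloride | CC(=O)Oc1ccc(/C=C/C(Cl)=O)cc1OC(C)=O | intermediate (not isolated)
17 | 1-O-TBS-3-O-[(E)-3,4-diacetoxycinnamoyl]-1,5-quinide | O[C@H]1[C@H]2C[C@@](O[Si](C)(C)C(C)(C)C)(C[C@H]1OC(=O)/C=C/c3ccc(OC(C)=O)c(OC(C)=O)c3)C(=O)O2 | intermediate
18 | p-coumaric acid | OC(=O)/C=C/c1ccc(O)cc1 | starting material
19 | (E)-3-(4-acetoxyphenyl)prop-2-enoic acid | CC(=O)Oc1ccc(/C=C/C(=O)O)cc1 | intermediate
20 | (E)-3-(4-acetoxyphenyl)prop-2-enoyl chloride | CC(=O)Oc1ccc(/C=C/C(Cl)=O)cc1 | intermediate (not isolated)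
21 | 1-O-TBS-3-O-[(E)-3,4-diacetoxycinnamoyl]-4-O-[(E)-4-acetoxycinnamoyl]-1,5-quinide | CC(=O)Oc3ccc(/C=C/C(=O)O[C@H]1[C@H]2C[C@@](O[Si](C)(C)C(C)(C)C)(C[C@H]1OC(=O)/C=C/c4ccc(OC(C)=O)c(OC(C)=O)c4)C(=O)O2)cc3 | intermediate
22 | 3-O-[(E)-3,4-diacetoxycinnamoyl]-4-O-[(E)-4-acetoxycinnamoyl]-1,5-quinide | CC(=O)Oc3ccc(/C=C/C(=O)O[C@H]1[C@H]2C[C@@](O)(C[C@H]1OC(=O)/C=C/c4ccc(OC(C)=O)c(OC(C)=O)c4)C(=O)O2)cc3 | intermediate
23 | (1R,3R,4S,5R)-3-O-caffeoyl-4-O-p-coumaroylquinic acid | O=C(/C=C/c1ccc(O)cc1)O[C@H]1[C@H](O)C[C@](O)(C(=O)O)C[C@H]1OC(=O)/C=C/c1ccc(O)c(O)c1 | target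

## Step count and least certain steps

Total: 14 steps. Longest linear sequence: 12 steps (1–8, 10, 12, 13, 14); steps 9 and 11 prepare the two acyl donors.

**Step 8 (key step).** After the first electron transfer the C4 ketyl may expel the lactone carboxylate (β-elimination that breaks C5–O5) faster than it adds to the C3 aldehyde. Plain reduction of both aldehydes or intermolecular coupling may compete. Loss of samarium chelation would erode the cis and facial selectivity. The dialdehyde 12 may also epimerise at C5 or lose silanol before it is reduced. The fallback keeps the C3–C4 closure but makes it an alkene. From 10, Wittig methylenation (Ph3P=CH2, THF, −78 °C) would give (3S,5R)-3-allyl-3-[(tert-butyldimethylsilyl)oxy]-5-vinyloxolan-2-one F1. Ring-closing metathesis with the second-generation Grubbs catalyst (CH2Cl2, 40 °C) would give (1S,5R)-1-[(tert-butyldimethylsilyl)oxy]-6-oxabicyclo[3.2.1]oct-3-en-7-one F2. Catalytic OsO4 with N-methylmorpholine N-oxide would then dihydroxylate F2 from the face away from the lactone bridge, and the route is rejoined at 13.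

**Step 3.** The oxygen transfer may show poor facial selectivity, placing the hydroxyl cis to the side chain, or the enolate may add to the sulfonimine by-product. The wrong C1 epimer is a diastereomer, separable at 7, and cannot close to a bridged bicycle later. As a fallback, from 5 the enolate would be trapped (LiN(iPr)2, Me3SiCl, THF, −78 °C) as the silyl ketene acetal [(2R)-4-allyl-2-{[(tert-butyldiphenylsilyl)oxy]methyl}-2,3-dihydrofuran-5-yl]oxy-trimethylsilane F3. Rubottom oxidation of F3 with dimethyldioxirane (acetone/CH2Cl2, −78 °C), a neutral oxidant with no nucleophilic by-product, followed by mild acidic work-up to remove the trimethylsilyl group, would give 7, where the route is rejoined.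

**Step 10 (with step 12).** Discrimination between O3 and O4 may be incomplete, and the caffeoyl group may migrate from O3 to O4 under the basic conditions of steps 10 and 12, which would give the regioisomeric mixed diester. As a fallback, from 13 silylation (TBSCl, imidazole, DMF, 0 °C) should take the equatorial O3 selectively and give 1,3-bis-O-TBS-1,5-quinide F4. Acylation of the only free hydroxyl O4 with 20 (generated from 19 as in step 12; pyridine, DMAP) would give 1,3-bis-O-TBS-4-O-[(E)-4-acetoxycinnamoyl]-1,5-quinide F5. HF·pyridine would remove both silyl ethers to give 4-O-[(E)-4-acetoxycinnamoyl]-1,5-quinide F6. Acylation of F6 with 16 at low temperature in pyridine would distinguish the secondary O3 from the tertiary O1 and rejoin the route at 22, replacing steps 10, 12 and 13.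

**Step 5.** The tertiary TBS ether may be lost together with the primary TBDPS ether, or cleavage may stall under buffered fluoride. As a fallback, from 7 TBAF/AcOH would remove the only silyl group and give (3S,5R)-3-allyl-3-hydroxy-5-(hydroxymethyl)oxolan-2-one F7. Double silylation (TBSOTf, 2,6-lutidine) would give (3S,5R)-3-allyl-3-[(tert-butyldimethylsilyl)oxy]-5-{[(tert-butyldimethylsilyl)oxy]methyl}oxolan-2-one F8. HF·pyridine buffered with pyridine in THF at 0 °C would then cleave the primary TBS ether far faster than the tertiary one, and the route is rejoined at 9.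

**Step 14.** During the long exposure needed to open the lactone, an acyl group may migrate under acid catalysis (O4 to the freed O5, or between O3 and O4) and the cinnamates may hydrolyse slowly. As a fallback, from 22 hydrazine acetate in DMF (0 °C → rt) would cleave the three aryl acetates by aminolysis and give 3-O-caffeoyl-4-O-p-coumaroyl-1,5-quinide F9. Only the lactone then has to be opened, by a short treatment with dilute aqueous HCl in THF, and the route is rejoined at 23.

## Further compounds

F1 | step 8 | (3S,5R)-3-allyl-3-[(tert-butyldimethylsilyl)oxy]-5-vinyloxolan-2-one | C=CC[C@]1(O[Si](C)(C)C(C)(C)C)C[C@H](C=C)OC1=O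
F2 | step 8 | (1S,5R)-1-[(tert-butyldimethylsilyl)oxy]-6-oxabicyclo[3.2.1]oct-3-en-7-one | C1=C[C@H]2C[C@@](O[Si](C)(C)C(C)(C)C)(C1)C(=O)O2
F3 | step 3 | [(2R)-4-allyl-2-{[(tert-butyldiphenylsilyl)oxy]methyl}-2,3-dihydrofuran-5-yl]oxy-trimethylsilane | C[Si](C)(C)OC1=C(CC=C)C[C@H](CO[Si](c2ccccc2)(c2ccccc2)C(C)(C)C)O1
F4 | step 10 | 1,3-bis-O-TBS-1,5-quinide | O[C@H]1[C@H]2C[C@@](O[Si](C)(C)C(C)(C)C)(C[C@H]1O[Si](C)(C)C(C)(C)C)C(=O)O2
F5 | step 10 | 1,3-bis-O-TBS-4-O-[(E)-4-acetoxycinnamoyl]-1,5-quinide | CC(=O)Oc3ccc(/C=C/C(=O)O[C@H]1[C@H]2C[C@@](O[Si](C)(C)C(C)(C)C)(C[C@H]1O[Si](C)(C)C(C)(C)C)C(=O)O2)cc3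
F6 | step 10 | 4-O-[(E)-4-acetoxycinnamoyl]-1,5-quinide | CC(=O)Oc3ccc(/C=C/C(=O)O[C@H]1[C@H]2C[C@@](O)(C[C@H]1O)C(=O)O2)cc3
F7 | step 5 | (3S,5R)-3-allyl-3-hydroxy-5-(hydroxymethyl)oxolan-2-one | C=CC[C@]1(O)C[C@H](CO)OC1=O
F8 | step 5 | (3S,5R)-3-allyl-3-[(tert-butyldimethylsilyl)oxy]-5-{[(tert-butyldimethylsilyl)oxy]methyl}oxolan-2-one | C=CC[C@]1(O[Si](C)(C)C(C)(C)C)C[C@H](CO[Si](C)(C)C(C)(C)C)OC1=O
F9 | step 14 | 3-O-caffeoyl-4-O-p-coumaroyl-1,5-quinide | O=C(/C=C/c1ccc(O)cc1)O[C@H]1[C@H]2C[C@@](O)(C[C@H]1OC(=O)/C=C/c3ccc(O)c(O)c3)C(=O)O2
A1 | alternative 1 | methyl (5R)-5-[(tert-butyldimethylsilyl)oxy]cyclohexa-1,3-diene-1-carboxylate | COC(=O)C1=CC=C[C@H](O[Si](C)(C)C(C)(C)C)C1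
A2 | alternative 1 | methyl 5-[(tert-butyldimethylsilyl)oxy]-2,3-dioxabicyclo[2.2.2]oct-7-ene-1-carboxylate (peroxide bridge anti to the silyloxy group) | COC(=O)[C@@]12C=C[C@@H](OO1)[C@H](O[Si](C)(C)C(C)(C)C)C2
A3 | alternative 2 | methyl shikimate | COC(=O)C1=C[C@@H](O)[C@@H](O)[C@H](O)C1
A4 | alternative 2 | methyl shikimate 1,2-epoxide (oxirane cis to O3) | COC(=O)[C@]12O[C@H]1[C@@H](O)[C@@H](O)[C@H](O)C2
A5 | alternative 2 | methyl quinate | COC(=O)[C@]1(O)C[C@@H](O)[C@@H](O)[C@H](O)C1
A6 | alternative 3 | buta-1,3-diene | C=CC=C
A7 | alternative 3 | 2-(benzoyloxy)acrolein | C=C(C=O)OC(=O)c1ccccc1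
A8 | alternative 3 | (1S)-1-formylcyclohex-3-en-1-yl benzoate | O=C[C@]1(OC(=O)c2ccccc2)CCC=CC1
A9 | alternative 3 | (1S,5R)-7-oxo-6-oxabicyclo[3.2.1]oct-3-en-1-yl benzoate | C1=C[C@H]2C[C@@](OC(=O)c3ccccc3)(C1)C(=O)O2
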